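the same everywhere: substrate 0.10 M
- cedar: reagent 0.10 M; run made earlier
- maple: reagent 0.15 M; run made earlier
- flask: reagent 0.200 M; time 15 min

- cedar (time / min: target / %, side product / %, substrate / %): 4.00: 55.9, 24.2, 4.3; 8.00: 55.2, 23.7, 3.4; 12.0: 54.9, 23.5, 3.5; 15.0: 54.5, 21.1, 0
- maple (time / min: target / %, side product / %, substrate / %): 1.33: 53.6, 38.6, 1.4; 3.00: 55.6, 39.7, 0; 6.00: 54.6, 40.2, 0.6; 15.0: 54.9, 39.3, 0.9

(standard deviation of a reading: 1 percentage point)

* why nothing more happens at 15 min, or that something still does (all of the substrate has reacted / the reagent has run out first / it is still moving)
* the target standing at 15 min, as a percentage of the substrate charged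
* the side product standing at 15 min, as a percentage of the substrate charged

- the numbers in the tables scatter with a standard deviation of 1 percentage point
- the reaction counts as stopped when no species that holds the substrate changes by six tenths of a point or more over the second half of the time

A small charge of substrate, 0.10 M, gave flat target and side product in both earlier runs. In cedar, target plus 2 times side product averages 101 % of the substrate charged, which matches the reagent charge. So this reckoning lets target cost one reagent and side product 2, and it takes the rate ratio to grow with reagent:

side product rate / target rate = [reagent] / [reagent]×

[target] = 0.5 · [reagent]× · ln(([reagent]× + 2[reagent]start) / ([reagent]× + 2[reagent]))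

The later maple readings average 0.0550 M target and 0.0397 M side product, so by this count maple keeps 0.0155 M reagent. A trial value of 0.10 M then returns 0.0986 M, the crossing concentration [reagent]×, the reagent level at which both products form equally fast. As a check, cedar with its reagent spent should hold 54.6 % target, and its readings average 55.1 %.

The flask starts with a rate ratio of 2.03, so side product leads. The crossing comes at 0.0257 M target and 0.0378 M side product. After that, target gains on side product. For the end level, a trial target of 0.0500 M returns 0.0454 M, and that returns 0.0477 M. This reckoning therefore ends near 0.0466 M: 46.6 % target and 53.4 % side product, with the substrate used up and 0.0466 M reagent left.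

The forecast calls the target “set by a fixed branch” and gives: all of the substrate has reacted, 55 % target, 44.5 % side product.

The flask gives: all of the substrate has reacted, 45.1 % target, 51.7 % side product. The reckoning stood 1.5 percentage points and 1.7 points above these, and the flask also holds 3.22 % self-condensation product, which the reckoning left out.

    substrate + reagent → target (k = 1.70 /M/s)
    substrate + 2 reagent → side product (k = 17.0 /M²/s)
    2 substrate → self-condensation product (k = 0.180 /M/s)

The flask is at rest. Substrate, the limiting reagent here, stands at 0 %, while reagent keeps 26 % of its charge, 0.0515 M, below [reagent]×. Target in the flask already stands at 45.1 % at 1.50 min. At 150 min, ten times the asked time, the flask shows 45.1 % target and 51.7 % side product, the same as at the asked time.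

A neighbour flask with 0.80 M reagent starts at a ratio of 8.11, and the same line gives 0.0132 M, then 0.0122 M, or 12.2 % target. That neighbour flask holds 12.4 % target and 87.4 % side product.

The readings were computed on assumed constants.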